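I asked where the reagent went.

- epsilon: substrate 0.50 M; reagent 0.45 M (fed, over 1.0 min); the very flask that is asked about, followed so far
- flask: substrate 0.50 M; reagent 0.450 M (fed, over 1.0 min); time 2.5 h
epsilon run (percent of the substrate charged)

| time / min | substrate / % | first product / % |
|---|---|---|
| 2.50 | 94.6 | 3.5 |
| 5.00 | 90.8 | 6.7 |
| 8.00 | 88.2 | 9.7 |
| 15.0 | 83.7 | 12.8 |
| 30.0 | 78.8 | 15.9 |

(standard deviation of a reading: 0.3 percentage points)
- what was read earlier has a scatter of 0.3 percentage points, one standard deviation
- a reading or a percentage of first product counts all its forms, free or not
- how much substrate there is at 2.5 h, in percent of the substrate charged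
- how much first product there is at 2.5 h, in percent of the substrate charged
- how much other mono adduct there is at 2.5 h, in percent of the substrate charged
- how much double product there is at 2.5 h, in percent of the substrate charged

I took the substrate's rate of loss, as a fraction of its charge, between successive readings:

0.0216 min⁻¹, 0.0152 min⁻¹, then 0.00643 min⁻¹, 0.00327 min⁻¹

This rate fell far more steeply than the substrate did, so I supposed that the reagent was disappearing. The rate's drop per amount of substrate taken equals its fractional fall per minute:

early 0.139 min⁻¹, late 0.0673 min⁻¹

I split this fall into two rates: a steady use on substrate (pseudo-first-order), and a loss of reagent to itself, proportional to the substrate rate.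

proportion 5.30; use on substrate 0.0416 min⁻¹

Over the last interval the self-loss stood to that use as 0.417. As this ratio runs down from r, with the substrate taken as steady, the share of reagent reaching substrate is the logarithm of one plus r, over r.

substrate taken in the end 25.3%; share of the reagent 28.1%

That share needs a ratio of self-loss to use on substrate at the start of 7.68, as read: the **start ratio**. I expected 74.7% substrate, and first product near 19.0%.

The forecast gave 63% substrate, 26% first product, 7% other mono adduct and 4% double product, citing “most likely inhibition or binding by first product”. Its substrate is lower than mine.

At 2.5 h the flask held 73.8% substrate, 20.2% first product, 5.88% other mono adduct and 0.0375% double product.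

    substrate + reagent → first product (k = 0.0550 M⁻¹ min⁻¹)
    crystals ⇌ first product, rate k2*(cs2 - [first product]) while solid is left; crystals form when [first product] > cs2 (solubility = 14.0 mM, k = 5.30 min⁻¹)
    reagent + other mono adduct → double product (k = 8.10 × 10⁻⁴ M⁻¹ min⁻¹)
    substrate + reagent → other mono adduct (k = 0.0160 M⁻¹ min⁻¹)
    reagent + first product → double product (k = 0.00230 M⁻¹ min⁻¹)
    2 reagent → homo dimer (k = 0.260 M⁻¹ min⁻¹)

At the end of the feed this flask's reagent was going to homo dimer faster than to substrate. At 2.50 h this flask's homo dimer held 70.7% of the charged reagent, the limiting reagent, and reaction with substrate had taken 29.1%, with 0.19% left. For a neighbour flask, the same but with 0.85 M of substrate, I scaled the start ratio to 4.52, which reckoned 80.0% substrate; that flask gave 78.9%.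

Readings and results stem from a simulated flask for an exercise, and the scatter is random.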